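## Structural features

The target is a 2,3-dihydro-1-benzofuran: a benzene ring (C3a, C4, C5, C6, C7, C7a) fused to a five-membered oxacycle (O1–C2–C3–C3a–C7a). C2 carries a 1-formylvinyl group (an α-substituted acrolein), C3 an acetoxy group, and C5 a 1-(acyloxy)ethyl chain whose acyl part is the (Z)-2-methylbut-2-enoyl (angeloyl) group. C2 (R) and C3 (S) are adjacent and trans. The third stereocentre, the (R)-carbinol carbon of the C5 chain, lies para to O1 and too far from the ring stereocentres for substrate control. Four groups are fragile: the enal (conjugate addition, polymerisation), the benzylic C3 acetate (loss of acetic acid aromatises the ring to a benzofuran), the para-alkoxybenzylic ester (ionises in acid) and the angelate (isomerises to the (E)-tiglate under nucleophilic catalysis, acid or prolonged heating). The real difficulty is to set the trans C2/C3 pair in the absolute sense and then unveil three differently functionalised oxygens (acetate, angelate, aldehyde) in an order that none of the fragile groups has to survive harsh steps. The key step exploits the position of the ring oxygen: O1 is bonded to C7a, which is para to C5, so with C5 at the acetyl oxidation level C7a is an SNAr-activated carbon and the O1–C7a bond can be closed last from an acyclic anti-diol.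

## Logic of the disconnections

**Enal.** 18 is taken back to 17 by returning the formyl carbon to the primary allylic alcohol level, and 17 to 16 by restoring the O–Si bond. The acrolein unit is the most reactive function, so it is made in the final step and every earlier step works on a silyl ether. The forward steps must be a near-neutral desilylation and a non-acidic oxidation that spare both esters.

**Angelate.** 16 is cut at the acyl C–O bond of the angelate into 13 and 14. This removes the isomerisation-prone (Z)-ester from all earlier chemistry and leaves a simple secondary benzylic alcohol. The forward acylation must go through acyl activation only (retention at the carbinol) and must not equilibrate the (Z)-double bond.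

**Carbinol.** 13 is traced to 12 by removing the carbinol C–H bond. The ketone is not only the precursor of the stereocentre but also the electron-withdrawing group that permits the ring closure, so this centre has to be created after the ring. The gain is the loss of the remote stereocentre. The demand is a catalyst-controlled reduction that leaves the 1,1-disubstituted alkene, the acetate and the silyl ether alone.

**Acetate.** 12 goes back to 11 by cutting the acetate O–acyl bond. The acetyl group is put on after ring closure because an ester next to a free hydroxyl would migrate or be cleaved under basic closure conditions.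

**Aryl ether (key).** 11 is opened at the O1–C7a bond, with fluorine placed on C7a, to give 10. This turns the bicycle into an acyclic anti-1,2-diol whose two stereocentres sit side by side in a chain, which is an aldol pattern. The forward step needs O-arylation through the C2 oxygen only, under a base mild enough for a methyl ketone and a silyl ether. The free diol is kept; the design choices are a migration-resistant silyl group on the primary oxygen and a carbonate base.

**Protecting groups.** 10 goes back to 9 (O–Si bond) and 9 to 8 (the C–O bonds of the isopropylidene acetal and the dioxolane, and the benzylic O–Si bond). A triol ketone cannot pass through organometallic and ylide steps, and all three masks fall in one acidic operation. The demands are primary-selective silylation and a hydrolysis that does not ionise the allylic or benzylic carbinols.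

**Methylene.** 8 is cut at the C=CH2 bond to ketone 7, and 7 at the O–Si bond to 6. The ketone is what makes the aldol possible. Methylenating a β-oxygenated ketone with an α-stereocentre risks retro-aldol, β-elimination and epimerisation, hence the silyl cap and a cold ylide addition.

**Aldol.** 6 is cut at the C–C bond between the carbinol carbon and the ring α-carbon (the future C3–C2 bond) into 4 and 5. One catalytic anti-aldol makes this bond and both ring stereocentres, and 5 delivers the C2 oxygen, the future vinyl carbon and the future formyl carbon together. The demand is enantio- and anti-selective enamine catalysis with an aromatic aldehyde.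

**Arene.** 4 is cut at the aryl–CHO bond to 2 (through 3), and 2 at the ketal C–O bonds to 1. Bromine marks the carbon ortho to fluorine and the acetyl group is already para to fluorine. The forward metalation must avoid aryne formation by loss of metal fluoride, and the ketone must be masked.

## Other disconnections considered

**Alternative 1:** The cut is the C2–C3 bond, with the ring closing in the same event. The precursor is the aryl allenyl ether 5-[(1R)-1-(tert-butyldimethylsilyloxy)ethyl]-2-(propa-1,2-dien-1-yloxy)benzaldehyde A2. In the forward step a chiral bisphosphine complex of CuCl with NaOtBu and B2pin2 would place boron on the central allene carbon. The resulting 2-boryl allylcopper would add through its oxygen-bearing carbon to the ortho aldehyde, giving (2R,3S)-5-[(1R)-1-(tert-butyldimethylsilyloxy)ethyl]-2-[1-(4,4,5,5-tetramethyl-1,3,2-dioxaborolan-2-yl)ethenyl]-2,3-dihydro-1-benzofuran-3-ol A1.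
- In its favour: one catalytic step would form a C–C bond, the ring and both ring stereocentres, where the chosen plan needs step 3 for the stereocentres and step 8 for the ring. On bond economy at the key step it is the better plan. The carbinol stereocentre is carried from the start, so no late ketone reduction is needed.
- Against it here: trans selectivity and high enantioselectivity would have to come from the least precedented step, an oxygen-substituted allylcopper closing a five-membered ring, where a cis outcome is a realistic possibility. Boron ends up on the carbon that must bear the formyl carbon, so a one-carbon homologation at boron (LiCH2Cl insertion, oxidation) and a further oxidation are needed. A2 requires a base-mediated propargyl-to-allenyl ether isomerisation next to an aldehyde.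
- Comparison: the end-point is structurally equivalent. Mechanistically the chosen ring closure creates no stereocentre and so has no stereochemical risk, whereas in A1 all the stereochemical risk sits in the key step. The step counts are expected to be about equal.

**Alternative 2:** The cut is the O1–C2 bond, traced to a chroman in which the ring oxygen is bonded to the CMe2 carbon: (3R,4S)-6-acetyl-3-hydroxy-2,2-dimethyl-3,4-dihydro-2H-chromen-4-yl acetate A4. A4 would come from 1-(2,2-dimethyl-2H-chromen-6-yl)ethanone A5 by Jacobsen–Katsuki epoxidation with a chiral [N,N'-bis(3,5-di-tert-butylsalicylidene)-1,2-cyclohexanediamine]MnCl complex and trans opening by acetic acid at C4. In the forward step Tf2O would activate the C3 hydroxyl; the ring oxygen would shift from the CMe2 carbon to C3 with inversion, and proton loss from the tertiary cation would give (2R,3S)-5-acetyl-2-(prop-1-en-2-yl)-2,3-dihydro-1-benzofuran-3-yl acetate A3.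
- In its favour: 2,2-dimethylchromenes are among the best substrates for that epoxidation, the trans relationship follows from two stereospecific events, and the acetate is already in place. A3 would be reached in roughly half the steps the chosen plan needs for 12, which is a clear advantage in step economy to the core.
- Against it here: the trans C4 acetate is also anti to the leaving group and can participate through an acetoxonium ion, which would give retention or scrambling at C3. Proton loss can occur in more than one direction. The oxygen on the isopropenyl methyl is missing and must come from an allylic oxidation (SeO2), which also attacks aryl methyl ketones (Riley oxidation) and the allylic methyls of an angelate. That oxidation would have to be placed after ketone reduction and before acylation, with extra protection steps.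
- Comparison: structurally the chosen plan brings the side-chain oxygen in with 5, while A3 needs a late C–H oxidation. Mechanistically a cationic rearrangement with two competing neighbouring groups stands against an addition–elimination with no stereochemical event. Most of the step advantage to A3 is expected to be lost in the oxidation-state adjustments afterwards.

**Alternative 3:** The cuts are C3a–C7a and C4–C5, so the benzene ring is built last. The precursor is (3R,4S)-3-[(6-acetylpyridazin-3-yl)oxy]-2-[(tert-butyldimethylsilyloxy)methyl]hex-1-en-5-yn-4-yl acetate A7, whose ether bond would come from 1-(6-chloropyridazin-3-yl)ethanone A8. On heating, the tethered terminal alkyne would add across C3 and C6 of the pyridazine and N2 would be expelled, giving (2R,3S)-5-acetyl-2-[3-(tert-butyldimethylsilyloxy)prop-1-en-2-yl]-2,3-dihydro-1-benzofuran-3-yl acetate A6.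
- In its favour: the tether fixes the arene substitution pattern. Both stereocentres and the acetate are present before the rings form and are not touched. No base is used, so ketone enolisation is not an issue, and in that respect it is better than the chosen step 8. Two C–C bonds and two rings form in one step. A6 is the analogue of 12, so the endgame would be the same, and on that point the two plans are equal.
- Against it here: pyridazines are sluggish azadienes and the 3-alkoxy group makes this one less electron-poor, so high temperatures are to be expected. Under those conditions a propargylic acetate can undergo sigmatropic acyl shift. The ether bond of A7 would itself need an intermolecular SNAr of a hindered secondary alkoxide on A8, with the neighbouring oxygen masked by a non-migrating group. The anti-configured enyne diol needs its own asymmetric synthesis and is no simpler than 10.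
- Comparison: structurally the stereochemical problem is unchanged and only moved to a less accessible acyclic precursor. Mechanistically the cascade is more bond-forming, but the chosen intramolecular SNAr runs under far milder conditions. The step count is expected to be equal or higher.

Key step: step 8

Remark (assumption on the chemistry): L-proline is taken to steer the enamine of 5 in the same facial sense as it does for cyclohexanone, which makes the anti-aldol 6 the (4S,1'S) isomer. The descriptors (1S,2R) for 10 and (2R,3S) for 11 were re-derived from the target and agree with each other and with a trans ring, so no structure needed correction.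

## Route

Step 1
Reactants: 1 1-(3-bromo-4-fluorophenyl)ethanone
Product: 2 2-(3-bromo-4-fluorophenyl)-2-methyl-1,3-dioxolane
Conditions: ethylene glycol, p-TsOH·H2O (cat.), toluene, reflux, Dean–Stark trap
Reagents that add atoms: ethylene glycol (OCCO)
Why: Acid-catalysed ketalisation driven by azeotropic removal of water; the dioxolane masks the ketone against the arylmagnesium reagent of step 2 and the ylide of step 5.

Step 2
Reactants: 2 2-(3-bromo-4-fluorophenyl)-2-methyl-1,3-dioxolane
Product: 4 2-fluoro-5-(2-methyl-1,3-dioxolan-2-yl)benzaldehyde, via arylmagnesium chloride 3 (not isolated)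
Conditions: iPrMgCl·LiCl, THF, 0 → 20 °C; then DMF, 0 °C; aq. NH4Cl
Reagents that add atoms: N,N-dimethylformamide (CN(C)C=O)
Why: Bromine–magnesium exchange is accelerated by the ortho fluorine and leaves the C–F bond intact; an arylmagnesium species ortho to fluorine does not eliminate to the aryne at these temperatures, which is the reason for preferring it to the aryllithium. Formylation with DMF (Bouveault aldehyde synthesis) stops at the hemiaminal alkoxide, which collapses to the aldehyde on work-up.

Step 3
Reactants: 4 2-fluoro-5-(2-methyl-1,3-dioxolan-2-yl)benzaldehyde, 5 2,2-dimethyl-1,3-dioxan-5-one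
Product: 6 (4S)-4-[(S)-[2-fluoro-5-(2-methyl-1,3-dioxolan-2-yl)phenyl](hydroxy)methyl]-2,2-dimethyl-1,3-dioxan-5-one
Conditions: L-proline (30 mol%), DMF, 4 °C
Reagents that add atoms: none
Why: Proline-catalysed direct aldol through the ring-locked (E)-enamine of 5; the carboxylic acid of the catalyst hydrogen-bonds the aldehyde and delivers it to one enamine face with the aryl group pseudo-equatorial in a chair-like transition state, which should set both new stereocentres as the anti (4S,1'S) pair. The ortho-fluoro aldehyde cannot enolise and is a good acceptor.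

Step 4
Reactants: 6 (4S)-4-[(S)-[2-fluoro-5-(2-methyl-1,3-dioxolan-2-yl)phenyl](hydroxy)methyl]-2,2-dimethyl-1,3-dioxan-5-one
Product: 7 (4S)-4-[(S)-[2-fluoro-5-(2-methyl-1,3-dioxolan-2-yl)phenyl](triethylsilyloxy)methyl]-2,2-dimethyl-1,3-dioxan-5-one
Conditions: Et3SiCl, imidazole, DMF, 0 °C
Reagents that add atoms: chlorotriethylsilane (CC[Si](Cl)(CC)CC)
Why: Silylation of the aldol hydroxyl under weakly basic conditions that tolerate both acetals; capping this oxygen removes the alkoxide that would trigger retro-aldol cleavage in step 5, and the group falls off again in step 6 without a step of its own.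

Step 5
Reactants: 7 (4S)-4-[(S)-[2-fluoro-5-(2-methyl-1,3-dioxolan-2-yl)phenyl](triethylsilyloxy)methyl]-2,2-dimethyl-1,3-dioxan-5-one
Product: 8 (4R)-4-[(S)-[2-fluoro-5-(2-methyl-1,3-dioxolan-2-yl)phenyl](triethylsilyloxy)methyl]-2,2-dimethyl-5-methylidene-1,3-dioxane
Conditions: Ph3PCH3Br, KOtBu, THF, 0 °C; then 7, −78 → 0 °C
Reagents that add atoms: methyltriphenylphosphonium bromide (C[P+](c1ccccc1)(c1ccccc1)c1ccccc1.[Br-])
Why: Wittig methylenation; the α,α'-dioxygenated ketone is highly electrophilic, so the ylide should add at low temperature faster than it deprotonates C4. C4 keeps its configuration; its descriptor changes from S to R only because the CIP ranking of its neighbours changes.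

Step 6
Reactants: 8 (4R)-4-[(S)-[2-fluoro-5-(2-methyl-1,3-dioxolan-2-yl)phenyl](triethylsilyloxy)methyl]-2,2-dimethyl-5-methylidene-1,3-dioxane
Product: 9 1-[3-[(1S,2R)-1,2-dihydroxy-3-(hydroxymethyl)but-3-en-1-yl]-4-fluorophenyl]ethanone
Conditions: 1 M aq. HCl, THF, 20 °C
Reagents that add atoms: water (O)
Why: Acid hydrolysis removes the isopropylidene acetal, the dioxolane and the triethylsilyl ether in one operation, with water supplying the oxygen of the regenerated ketone. The fluorinated arene disfavours benzylic ionisation and dilute acid at room temperature should not ionise the allylic carbinol, so both stereocentres are retained.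

Step 7
Reactants: 9 1-[3-[(1S,2R)-1,2-dihydroxy-3-(hydroxymethyl)but-3-en-1-yl]-4-fluorophenyl]ethanone
Product: 10 1-[3-[(1S,2R)-3-[(tert-butyldiphenylsilyloxy)methyl]-1,2-dihydroxybut-3-en-1-yl]-4-fluorophenyl]ethanone
Conditions: tBuPh2SiCl, imidazole, CH2Cl2, 0 °C
Reagents that add atoms: tert-butylchlorodiphenylsilane (CC(C)(C)[Si](Cl)(c1ccccc1)c1ccccc1)
Why: The bulky silyl chloride reacts with the unhindered primary allylic hydroxyl much faster than with the two secondary ones. The tert-butyldiphenylsilyl group is chosen because it resists base-induced oxygen-to-oxygen migration in step 8 and survives steps 9 to 11.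

Step 8
Reactants: 10 1-[3-[(1S,2R)-3-[(tert-butyldiphenylsilyloxy)methyl]-1,2-dihydroxybut-3-en-1-yl]-4-fluorophenyl]ethanone
Product: 11 1-[(2R,3S)-2-[3-(tert-butyldiphenylsilyloxy)prop-1-en-2-yl]-3-hydroxy-2,3-dihydro-1-benzofuran-5-yl]ethanone
Conditions: Cs2CO3, DMSO (0.02 M), 20 → 50 °C
Reagents that add atoms: none
Why: Cs2CO3 sets up a small equilibrium concentration of the C2 alkoxide, which adds to C7a (ipso to fluorine) to give a Meisenheimer anion whose charge is taken up by the para acetyl group; loss of fluoride then restores the arene (addition–elimination SNAr with rate-limiting addition, hence fluoride as leaving group). The closest known reaction type is the intramolecular SNAr etherification of alkoxides onto aryl fluorides activated by a para acyl group. The ring O1–C2–C3–C3a–C7a closes in a 5-exo-trig mode, counted through the C7a=C7 bond whose electrons move out of the new ring toward C5. No stereocentre is formed and no bond to C1 or C2 of 10 is broken, so the (1S,2R) anti-diol is carried unchanged into the trans-(2R,3S) ring. The only selectivity needed is between oxygens: the benzylic oxygen could close nothing larger than a four-membered ring and the primary oxygen is silylated, so only the C2 oxygen can reach C7a. A carbonate base leaves the methyl ketone largely un-enolised, which keeps the arene activated and suppresses aldol self-condensation, and high dilution disfavours intermolecular O-arylation.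

Step 9
Reactants: 11 1-[(2R,3S)-2-[3-(tert-butyldiphenylsilyloxy)prop-1-en-2-yl]-3-hydroxy-2,3-dihydro-1-benzofuran-5-yl]ethanone
Product: 12 (2R,3S)-5-acetyl-2-[3-(tert-butyldiphenylsilyloxy)prop-1-en-2-yl]-2,3-dihydro-1-benzofuran-3-yl acetate
Conditions: Ac2O, pyridine, DMAP (cat.), CH2Cl2, 0 → 20 °C
Reagents that add atoms: acetic anhydride (CC(=O)OC(C)=O)
Why: Standard acylation of the only free hydroxyl with retention at C3. In the trans isomer the C2 hydrogen and the C3 acetoxy group are cis, so anti elimination to the benzofuran has no suitable geometry under these mild conditions.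

Step 10
Reactants: 12 (2R,3S)-5-acetyl-2-[3-(tert-butyldiphenylsilyloxy)prop-1-en-2-yl]-2,3-dihydro-1-benzofuran-3-yl acetate
Product: 13 (2R,3S)-2-[3-(tert-butyldiphenylsilyloxy)prop-1-en-2-yl]-5-[(1R)-1-hydroxyethyl]-2,3-dihydro-1-benzofuran-3-yl acetate
Conditions: RuCl[(R,R)-TsDPEN](p-cymene) (2 mol%), HCO2H–Et3N (5:2), CH2Cl2, 30 °C
Reagents that add atoms: none
Why: Noyori asymmetric transfer hydrogenation; the Ru–H/N–H pair of the (R,R)-complex transfers hydride and proton to the C=O in an outer-sphere six-membered transition state and should deliver hydride to the Si face, setting the (R)-carbinol under catalyst control. Alkene, acetate and silyl ether are not substrates for this mechanism, which is why it is preferred to a borane reduction next to a 1,1-disubstituted alkene. Any material of the enantiomeric ring series becomes a diastereomer here and can be removed.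

Step 11
Reactants: 13 (2R,3S)-2-[3-(tert-butyldiphenylsilyloxy)prop-1-en-2-yl]-5-[(1R)-1-hydroxyethyl]-2,3-dihydro-1-benzofuran-3-yl acetate, 14 angelic acid [(2Z)-2-methylbut-2-enoic acid]
Product: 16 (1R)-1-[(2R,3S)-3-acetoxy-2-[3-(tert-butyldiphenylsilyloxy)prop-1-en-2-yl]-2,3-dihydro-1-benzofuran-5-yl]ethyl (2Z)-2-methylbut-2-enoate, via angelic 2,4,6-trichlorobenzoic anhydride 15 (not isolated)
Conditions: 14, 2,4,6-trichlorobenzoyl chloride, Et3N, toluene, 20 °C; then 13, toluene, 70 °C (no DMAP)
Reagents that add atoms: none
Why: Yamaguchi-type mixed-anhydride esterification; the alcohol attacks the angeloyl carbonyl of 15 because the other carbonyl is shielded by two ortho chlorines. The carbinol C–O bond is not broken, so the (R) centre is retained, and leaving out DMAP avoids the conjugate addition–elimination pathway that turns the (Z)-acyl group into the (E)-isomer.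

Step 12
Reactants: 16 (1R)-1-[(2R,3S)-3-acetoxy-2-[3-(tert-butyldiphenylsilyloxy)prop-1-en-2-yl]-2,3-dihydro-1-benzofuran-5-yl]ethyl (2Z)-2-methylbut-2-enoate
Product: 17 (1R)-1-[(2R,3S)-3-acetoxy-2-(3-hydroxyprop-1-en-2-yl)-2,3-dihydro-1-benzofuran-5-yl]ethyl (2Z)-2-methylbut-2-enoate
Conditions: HF·pyridine, pyridine, THF, 0 → 20 °C
Reagents that add atoms: none
Why: Fluoride-driven cleavage of the Si–O bond; the pyridine buffer should keep the medium too weakly acidic to ionise the para-alkoxybenzylic angelate or the C3 acetate, and fluoride at this acidity does not attack esters.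

Step 13
Reactants: 17 (1R)-1-[(2R,3S)-3-acetoxy-2-(3-hydroxyprop-1-en-2-yl)-2,3-dihydro-1-benzofuran-5-yl]ethyl (2Z)-2-methylbut-2-enoate
Product: 18 (1R)-1-[(2R,3S)-3-acetoxy-2-(3-oxoprop-1-en-2-yl)-2,3-dihydro-1-benzofuran-5-yl]ethyl (2Z)-2-methylbut-2-enoate
Conditions: Dess–Martin periodinane, pyridine, CH2Cl2, 0 → 20 °C
Reagents that add atoms: none
Why: Dess–Martin oxidation; ligand exchange of the primary allylic alcohol at iodine and removal of the carbinol hydrogen should give the aldehyde without over-oxidation. Pyridine buffers the acetic acid released, and no stereocentre is involved.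

## Compound list

1 | 1-(3-bromo-4-fluorophenyl)ethanone | CC(=O)c1ccc(F)c(Br)c1 | starting material
2 | 2-(3-bromo-4-fluorophenyl)-2-methyl-1,3-dioxolane | CC1(OCCO1)c1ccc(F)c(Br)c1 | intermediate
3 | [2-fluoro-5-(2-methyl-1,3-dioxolan-2-yl)phenyl]magnesium chloride | CC1(OCCO1)c1ccc(F)c([Mg]Cl)c1 | intermediate (not isolated)
4 | 2-fluoro-5-(2-methyl-1,3-dioxolan-2-yl)benzaldehyde | CC1(OCCO1)c1ccc(F)c(C=O)c1 | intermediate
5 | 2,2-dimethyl-1,3-dioxan-5-one | CC1(C)OCC(=O)CO1 | starting material
6 | (4S)-4-[(S)-[2-fluoro-5-(2-methyl-1,3-dioxolan-2-yl)phenyl](hydroxy)methyl]-2,2-dimethyl-1,3-dioxan-5-one | CC1(C)OCC(=O)[C@@H](O1)[C@@H](O)c1cc(ccc1F)C1(C)OCCO1 | intermediate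
7 | (4S)-4-[(S)-[2-fluoro-5-(2-methyl-1,3-dioxolan-2-yl)phenyl](triethylsilyloxy)methyl]-2,2-dimethyl-1,3-dioxan-5-one | CC1(C)OCC(=O)[C@@H](O1)[C@@H](O[Si](CC)(CC)CC)c1cc(ccc1F)C1(C)OCCO1 | intermediate
8 | (4R)-4-[(S)-[2-fluoro-5-(2-methyl-1,3-dioxolan-2-yl)phenyl](triethylsilyloxy)methyl]-2,2-dimethyl-5-methylidene-1,3-dioxane | CC1(C)OCC(=C)[C@@H](O1)[C@@H](O[Si](CC)(CC)CC)c1cc(ccc1F)C1(C)OCCO1 | intermediate
9 | 1-[3-[(1S,2R)-1,2-dihydroxy-3-(hydroxymethyl)but-3-en-1-yl]-4-fluorophenyl]ethanone | C=C(CO)[C@@H](O)[C@@H](O)c1cc(C(C)=O)ccc1F | intermediate
10 | 1-[3-[(1S,2R)-3-[(tert-butyldiphenylsilyloxy)methyl]-1,2-dihydroxybut-3-en-1-yl]-4-fluorophenyl]ethanone | C=C(CO[Si](c1ccccc1)(c1ccccc1)C(C)(C)C)[C@@H](O)[C@@H](O)c1cc(C(C)=O)ccc1F | intermediate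
11 | 1-[(2R,3S)-2-[3-(tert-butyldiphenylsilyloxy)prop-1-en-2-yl]-3-hydroxy-2,3-dihydro-1-benzofuran-5-yl]ethanone | C=C(CO[Si](c1ccccc1)(c1ccccc1)C(C)(C)C)[C@H]1Oc2ccc(C(C)=O)cc2[C@@H]1O | intermediate
12 | (2R,3S)-5-acetyl-2-[3-(tert-butyldiphenylsilyloxy)prop-1-en-2-yl]-2,3-dihydro-1-benzofuran-3-yl acetate | C=C(CO[Si](c1ccccc1)(c1ccccc1)C(C)(C)C)[C@H]1Oc2ccc(C(C)=O)cc2[C@@H]1OC(C)=O | intermediate
13 | (2R,3S)-2-[3-(tert-butyldiphenylsilyloxy)prop-1-en-2-yl]-5-[(1R)-1-hydroxyethyl]-2,3-dihydro-1-benzofuran-3-yl acetate | C=C(CO[Si](c1ccccc1)(c1ccccc1)C(C)(C)C)[C@H]1Oc2ccc([C@@H](C)O)cc2[C@@H]1OC(C)=O | intermediate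
14 | angelic acid [(2Z)-2-methylbut-2-enoic acid] | C/C=C(/C)C(=O)O | starting material
15 | (2Z)-2-methylbut-2-enoic 2,4,6-trichlorobenzoic anhydride | C/C=C(/C)C(=O)OC(=O)c1c(Cl)cc(Cl)cc1Cl | intermediate (not isolated)
16 | (1R)-1-[(2R,3S)-3-acetoxy-2-[3-(tert-butyldiphenylsilyloxy)prop-1-en-2-yl]-2,3-dihydro-1-benzofuran-5-yl]ethyl (2Z)-2-methylbut-2-enoate | C=C(CO[Si](c1ccccc1)(c1ccccc1)C(C)(C)C)[C@H]1Oc2ccc([C@@H](C)OC(=O)/C(C)=C\C)cc2[C@@H]1OC(C)=O | intermediate
17 | (1R)-1-[(2R,3S)-3-acetoxy-2-(3-hydroxyprop-1-en-2-yl)-2,3-dihydro-1-benzofuran-5-yl]ethyl (2Z)-2-methylbut-2-enoate | C=C(CO)[C@H]1Oc2ccc([C@@H](C)OC(=O)/C(C)=C\C)cc2[C@@H]1OC(C)=O | intermediate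
18 | (1R)-1-[(2R,3S)-3-acetoxy-2-(3-oxoprop-1-en-2-yl)-2,3-dihydro-1-benzofuran-5-yl]ethyl (2Z)-2-methylbut-2-enoate | C=C(C=O)[C@H]1Oc2ccc([C@@H](C)OC(=O)/C(C)=C\C)cc2[C@@H]1OC(C)=O | target

## Step count and least certain steps

Total: 13 steps. Longest linear sequence: 13 steps from 1; compounds 5 and 14 enter as commercial reactants.

**Step 8 (key step).** The alkoxide concentration under carbonate may be too low for a useful rate. The obvious remedies, stronger base and heat, bring on enolisation of the methyl ketone, which turns the activating group into an electron-releasing enolate and opens aldol self-condensation. They also bring on migration of the silyl group from the primary oxygen to the C2 oxygen, which removes the nucleophile. The fallback sets out from 9. The ring is closed on the unprotected triol (Cs2CO3 or KOtBu, DMSO), where there is no silyl group to migrate and the five-membered closure through the C2 oxygen should outrun the seven-membered closure through the primary oxygen. This gives 1-[(2R,3S)-3-hydroxy-2-(3-hydroxyprop-1-en-2-yl)-2,3-dihydro-1-benzofuran-5-yl]ethanone F1. Selective silylation of its primary allylic hydroxyl with tBuPh2SiCl and imidazole rejoins the route at 11.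

**Step 3.** Facial control and the anti/syn ratio may be incomplete with an aromatic acceptor, turnover may be slow, and the adduct can equilibrate by retro-aldol while 5 undergoes self-aldolisation. Residual enantiomer is in any case converted into a separable diastereomer at step 10. The fallback sets out from 4 and 5. The dicyclohexylboron enolate of 5 (Cy2BCl, Et3N, Et2O, −78 °C, then 4, oxidative work-up) reacts through a closed chair transition state from the ring-locked (E)-enolate and should give the anti aldol as a racemate. Preparative chromatography on a chiral stationary phase then separates 6 from its enantiomer (4R)-4-[(R)-[2-fluoro-5-(2-methyl-1,3-dioxolan-2-yl)phenyl](hydroxy)methyl]-2,2-dimethyl-1,3-dioxan-5-one F2, which is set aside. The route is rejoined at 6.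

**Step 5.** The ylide may act as a base instead of a nucleophile, with deprotonation at C4 leading to loss of configuration or β-elimination of the silyloxy group. The fallback sets out from 7. Addition of Me3SiCH2MgCl in the presence of anhydrous CeCl3 (THF, −78 → 0 °C), a weakly basic organometallic, should give (4S)-4-[(S)-[2-fluoro-5-(2-methyl-1,3-dioxolan-2-yl)phenyl](triethylsilyloxy)methyl]-2,2-dimethyl-5-[(trimethylsilyl)methyl]-1,3-dioxan-5-ol F3 as a mixture of C5 epimers. The aqueous HCl–THF treatment of step 6 then effects acid-promoted Peterson elimination together with removal of the three protecting groups, and the route is rejoined at 9.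

**Step 11.** The activated acid may isomerise from (Z) to (E) at the temperature needed to acylate a secondary benzylic alcohol, or the acylation may stall so that the para-alkoxybenzylic alcohol is exposed to hot ammonium salts for long periods. The fallback sets out from 13 and builds the (Z)-alkene after the ester bond. Esterification with 2-[bis(2,2,2-trifluoroethoxy)phosphoryl]propanoic acid (EDC·HCl, DMAP cat., CH2Cl2, 0 °C) gives (1R)-1-[(2R,3S)-3-acetoxy-2-[3-(tert-butyldiphenylsilyloxy)prop-1-en-2-yl]-2,3-dihydro-1-benzofuran-5-yl]ethyl 2-[bis(2,2,2-trifluoroethoxy)phosphoryl]propanoate F4. Still–Gennari olefination with acetaldehyde (KN(SiMe3)2, 18-crown-6, THF, −78 °C) should form the (Z)-trisubstituted ester kinetically, and the route is rejoined at 16.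

**Step 12.** Cleavage of the hindered silyl ether may be slow, and long exposure to acidic fluoride invites ionisation at the para-alkoxybenzylic ester or loss of acetic acid toward the benzofuran. The fallback sets out from 12, where the ring is still electron-poor, and exchanges the silyl group for a much more labile one.
- HF·pyridine gives (2R,3S)-5-acetyl-2-(3-hydroxyprop-1-en-2-yl)-2,3-dihydro-1-benzofuran-3-yl acetate F5.
- Et3SiCl and imidazole give (2R,3S)-5-acetyl-2-[3-(triethylsilyloxy)prop-1-en-2-yl]-2,3-dihydro-1-benzofuran-3-yl acetate F6.
- Transfer hydrogenation as in step 10 gives (2R,3S)-5-[(1R)-1-hydroxyethyl]-2-[3-(triethylsilyloxy)prop-1-en-2-yl]-2,3-dihydro-1-benzofuran-3-yl acetate F7.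
- Acylation as in step 11 gives (1R)-1-[(2R,3S)-3-acetoxy-2-[3-(triethylsilyloxy)prop-1-en-2-yl]-2,3-dihydro-1-benzofuran-5-yl]ethyl (2Z)-2-methylbut-2-enoate F8.
- Brief treatment with pyridine-buffered HF·pyridine at 0 °C removes the triethylsilyl group within minutes and rejoins the route at 17.

## Further compounds

F1 | step 8 | 1-[(2R,3S)-3-hydroxy-2-(3-hydroxyprop-1-en-2-yl)-2,3-dihydro-1-benzofuran-5-yl]ethanone | C=C(CO)[C@H]1Oc2ccc(C(C)=O)cc2[C@@H]1O
F2 | step 3 | (4R)-4-[(R)-[2-fluoro-5-(2-methyl-1,3-dioxolan-2-yl)phenyl](hydroxy)methyl]-2,2-dimethyl-1,3-dioxan-5-one | CC1(C)OCC(=O)[C@H](O1)[C@H](O)c1cc(ccc1F)C1(C)OCCO1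
F3 | step 5 | (4S)-4-[(S)-[2-fluoro-5-(2-methyl-1,3-dioxolan-2-yl)phenyl](triethylsilyloxy)methyl]-2,2-dimethyl-5-[(trimethylsilyl)methyl]-1,3-dioxan-5-ol (C5 epimers) | CC1(C)OCC(O)(C[Si](C)(C)C)[C@@H](O1)[C@@H](O[Si](CC)(CC)CC)c1cc(ccc1F)C1(C)OCCO1
F4 | step 11 | (1R)-1-[(2R,3S)-3-acetoxy-2-[3-(tert-butyldiphenylsilyloxy)prop-1-en-2-yl]-2,3-dihydro-1-benzofuran-5-yl]ethyl 2-[bis(2,2,2-trifluoroethoxy)phosphoryl]propanoate | C=C(CO[Si](c1ccccc1)(c1ccccc1)C(C)(C)C)[C@H]1Oc2ccc([C@@H](C)OC(=O)C(C)P(=O)(OCC(F)(F)F)OCC(F)(F)F)cc2[C@@H]1OC(C)=O
F5 | step 12 | (2R,3S)-5-acetyl-2-(3-hydroxyprop-1-en-2-yl)-2,3-dihydro-1-benzofuran-3-yl acetate | C=C(CO)[C@H]1Oc2ccc(C(C)=O)cc2[C@@H]1OC(C)=O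
F6 | step 12 | (2R,3S)-5-acetyl-2-[3-(triethylsilyloxy)prop-1-en-2-yl]-2,3-dihydro-1-benzofuran-3-yl acetate | C=C(CO[Si](CC)(CC)CC)[C@H]1Oc2ccc(C(C)=O)cc2[C@@H]1OC(C)=O
F7 | step 12 | (2R,3S)-5-[(1R)-1-hydroxyethyl]-2-[3-(triethylsilyloxy)prop-1-en-2-yl]-2,3-dihydro-1-benzofuran-3-yl acetate | C=C(CO[Si](CC)(CC)CC)[C@H]1Oc2ccc([C@@H](C)O)cc2[C@@H]1OC(C)=O
F8 | step 12 | (1R)-1-[(2R,3S)-3-acetoxy-2-[3-(triethylsilyloxy)prop-1-en-2-yl]-2,3-dihydro-1-benzofuran-5-yl]ethyl (2Z)-2-methylbut-2-enoate | C=C(CO[Si](CC)(CC)CC)[C@H]1Oc2ccc([C@@H](C)OC(=O)/C(C)=C\C)cc2[C@@H]1OC(C)=O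
A1 | alternative 1 | (2R,3S)-5-[(1R)-1-(tert-butyldimethylsilyloxy)ethyl]-2-[1-(4,4,5,5-tetramethyl-1,3,2-dioxaborolan-2-yl)ethenyl]-2,3-dihydro-1-benzofuran-3-ol | C=C(B1OC(C)(C)C(C)(C)O1)[C@H]1Oc2ccc([C@@H](C)O[Si](C)(C)C(C)(C)C)cc2[C@@H]1O
A2 | alternative 1 | 5-[(1R)-1-(tert-butyldimethylsilyloxy)ethyl]-2-(propa-1,2-dien-1-yloxy)benzaldehyde | C=C=COc1ccc(cc1C=O)[C@@H](C)O[Si](C)(C)C(C)(C)C
A3 | alternative 2 | (2R,3S)-5-acetyl-2-(prop-1-en-2-yl)-2,3-dihydro-1-benzofuran-3-yl acetate | C=C(C)[C@H]1Oc2ccc(C(C)=O)cc2[C@@H]1OC(C)=O
A4 | alternative 2 | (3R,4S)-6-acetyl-3-hydroxy-2,2-dimethyl-3,4-dihydro-2H-chromen-4-yl acetate | CC1(C)Oc2ccc(C(C)=O)cc2[C@H](OC(C)=O)[C@H]1O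
A5 | alternative 2 | 1-(2,2-dimethyl-2H-chromen-6-yl)ethanone | CC(=O)c1ccc2OC(C)(C)C=Cc2c1
A6 | alternative 3 | (2R,3S)-5-acetyl-2-[3-(tert-butyldimethylsilyloxy)prop-1-en-2-yl]-2,3-dihydro-1-benzofuran-3-yl acetate | C=C(CO[Si](C)(C)C(C)(C)C)[C@H]1Oc2ccc(C(C)=O)cc2[C@@H]1OC(C)=O
A7 | alternative 3 | (3R,4S)-3-[(6-acetylpyridazin-3-yl)oxy]-2-[(tert-butyldimethylsilyloxy)methyl]hex-1-en-5-yn-4-yl acetate | C=C(CO[Si](C)(C)C(C)(C)C)[C@@H](Oc1ccc(nn1)C(C)=O)[C@@H](OC(C)=O)C#C
A8 | alternative 3 | 1-(6-chloropyridazin-3-yl)ethanone | CC(=O)c1ccc(Cl)nn1
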